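**Strategy.** The 1,2-dione is not made by acylating the arene or by oxidising a deoxybenzoin. Its two carbons are first joined inside a lactone: an arylacetate tethered through the 7-oxygen of a fully substituted chromene salicylate closes to a 3-aryl-4-hydroxycoumarin (4'-O-silyl scandenin). The key step then deletes the tether carbon: O2 enters at the enol carbon C3 of the coumarin, the lactone carbonyl C2 leaves as CO2, and in one operation C3 becomes the second ketone while lactone oxygen O1 is released as the chelated 7-OH beside the prenyl group. The feature exploited is the ortho-hydroxyaryl 1,2-dione array C7(OH)–C6–C(=O)–C(=O)–Ar on ring A.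

Key step: step 9

Remark: the target has no stereocentre and no stereogenic double bond, so it is achiral and no stereocontrol is needed. Chromene compounds use 2H-chromene numbering (O1, C2 gem-dimethyl, C5 OMe, C6 acyl, C7 OH, C8 prenyl). The coumarin stage uses pyrano[3,2-g]chromen-2-one numbering (O1, C2 lactone C=O, C3 aryl, C4 OH, C5 OMe, C10 prenyl). 5-Methoxyresorcinol, (4-hydroxyphenyl)acetic acid and all reagents named are assumed to be commercial.

Step 1
Reactants: 1 5-methoxybenzene-1,3-diol
Product: 2 1-methoxy-3,5-bis(methoxymethoxy)benzene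
Conditions: NaH (2.5 equiv), MOMCl (2.4 equiv), DMF, 0 °C to rt
Reagents that add atoms: chloromethyl methyl ether, COCCl
Why: Williamson-type O-alkylation of both phenoxides (MOM protection) installs the two strong ortho-directing groups needed for the next two steps, and no stereocentre is formed.

Step 2
Reactants: 2 1-methoxy-3,5-bis(methoxymethoxy)benzene
Product: 4 5-methoxy-1,3-bis(methoxymethoxy)-2-(3-methylbut-2-en-1-yl)benzene, via aryllithium 3 (not isolated)
Conditions: n-BuLi (1.15 equiv), THF, 0 °C; then CuBr·SMe2 (10 mol %), prenyl bromide (1.3 equiv), −78 °C to rt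
Reagents that add atoms: prenyl bromide (1-bromo-3-methylbut-2-ene), CC(C)=CCBr
Why: Directed ortho-metalation should occur at the position flanked by both OMOM groups (cooperative direction, stronger than OMe), and copper-catalysed allylic substitution then gives the linear prenyl arene.

Step 3
Reactants: 4 5-methoxy-1,3-bis(methoxymethoxy)-2-(3-methylbut-2-en-1-yl)benzene
Product: 6 methyl 6-methoxy-2,4-bis(methoxymethoxy)-3-(3-methylbut-2-en-1-yl)benzoate, via ring aryllithium 5 (not isolated)
Conditions: n-BuLi (1.2 equiv), TMEDA (1.2 equiv), THF, −78 to −20 °C; then added to ClCO2Me (3 equiv), THF, −78 °C to rt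
Reagents that add atoms: methyl chloroformate, COC(=O)Cl
Why: A second directed ortho-metalation at one of the two equivalent ring positions between OMOM and OMe is followed by acylation with excess chloroformate, and the 2,6-dioxygenated ester is too hindered to add a second aryllithium.

Step 4
Reactants: 6 methyl 6-methoxy-2,4-bis(methoxymethoxy)-3-(3-methylbut-2-en-1-yl)benzoate
Product: 7 methyl 2,4-dihydroxy-6-methoxy-3-(3-methylbut-2-en-1-yl)benzoate
Conditions: conc. HCl (cat.), MeOH, rt to 40 °C
Reagents that add atoms: none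
Why: Acid-catalysed acetal exchange with methanol (MOM cleavage) is mild enough to leave the prenyl group uncyclised, and the methyl ester cannot be scrambled in methanol.

Step 5
Reactants: 7 methyl 2,4-dihydroxy-6-methoxy-3-(3-methylbut-2-en-1-yl)benzoate
Product: 9 methyl 7-hydroxy-5-methoxy-2,2-dimethyl-8-(3-methylbut-2-en-1-yl)-2H-chromene-6-carboxylate, via ortho-quinone methide 8 (not isolated)
Conditions: 3-methylbut-2-enal (2 equiv), ethylenediammonium diacetate (20 mol %), toluene, reflux
Reagents that add atoms: 3-methylbut-2-enal, CC(C)=CC=O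
Why: Amine-catalysed Knoevenagel-type condensation at the only free ring carbon gives an ortho-quinone methide that closes by oxa-6π electrocyclisation onto the non-chelated 4-oxygen, and since the chelated 2-OH has no free ortho carbon only one chromene can form.

Step 6
Reactants: 10 (4-hydroxyphenyl)acetic acid
Product: 12 {4-[(tert-butyldimethylsilyl)oxy]phenyl}acetic acid, via bis-silyl ester 11 (not isolated)
Conditions: TBSCl (2.3 equiv), imidazole (5 equiv), DMF, rt; then K2CO3 (cat.), MeOH–H2O, rt; citric acid work-up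
Reagents that add atoms: tert-butyldimethylsilyl chloride, CC(C)(C)[Si](C)(C)Cl
Why: Exhaustive silylation followed by selective solvolysis of the labile silyl ester is the standard way to protect the phenol of a hydroxy acid.

Step 7
Reactants: 9 methyl 7-hydroxy-5-methoxy-2,2-dimethyl-8-(3-methylbut-2-en-1-yl)-2H-chromene-6-carboxylate; 12 {4-[(tert-butyldimethylsilyl)oxy]phenyl}acetic acid
Product: 13 methyl 7-[(2-{4-[(tert-butyldimethylsilyl)oxy]phenyl}acetyl)oxy]-5-methoxy-2,2-dimethyl-8-(3-methylbut-2-en-1-yl)-2H-chromene-6-carboxylate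
Conditions: DCC (1.3 equiv), DMAP (0.2 equiv), CH2Cl2, 0 °C to rt
Reagents that add atoms: none
Why: Steglich esterification should acylate the only free hydroxyl, the chelated 7-OH, and so tether the benzylic carbon next to the ring ester.

Step 8
Reactants: 13 methyl 7-[(2-{4-[(tert-butyldimethylsilyl)oxy]phenyl}acetyl)oxy]-5-methoxy-2,2-dimethyl-8-(3-methylbut-2-en-1-yl)-2H-chromene-6-carboxylate
Product: 14 3-{4-[(tert-butyldimethylsilyl)oxy]phenyl}-4-hydroxy-5-methoxy-8,8-dimethyl-10-(3-methylbut-2-en-1-yl)-2H,8H-pyrano[3,2-g]chromen-2-one (4'-O-TBS-scandenin)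
Conditions: LiHMDS (3 equiv), THF, −78 to 0 °C; cold 0.5 M HCl work-up
Reagents that add atoms: none
Why: Intramolecular Claisen (Dieckmann-type) condensation, in which the benzylic ester enolate attacks the neighbouring methyl ester in a 6-exo-trig closure and deprotonation of the acidic 4-hydroxycoumarin drives the equilibrium.

Step 9
Reactants: 14 3-{4-[(tert-butyldimethylsilyl)oxy]phenyl}-4-hydroxy-5-methoxy-8,8-dimethyl-10-(3-methylbut-2-en-1-yl)-2H,8H-pyrano[3,2-g]chromen-2-one
Product: 17 1-{4-[(tert-butyldimethylsilyl)oxy]phenyl}-2-[7-hydroxy-5-methoxy-2,2-dimethyl-8-(3-methylbut-2-en-1-yl)-2H-chromen-6-yl]ethane-1,2-dione (4'-O-TBS-derrisdione A), via C3-hydroperoxide 15 (not isolated), via dioxetanone 16 (not isolated)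
Conditions: Cu(OAc)2 (20 mol %), pyridine (5 equiv), O2 (1 atm), MeCN–H2O (50:1), 40 °C
Reagents that add atoms: dioxygen, O=O
Why: Proposed new method: the copper(II)-bound coumarin enolate should be oxidised by inner-sphere electron transfer to the C3 radical (benzylic, between two carbonyls, stabilised by the p-silyloxyphenyl group), which traps triplet O2 and is reduced by Cu(I) to the C3 peroxide 15; its terminal oxygen adds to the lactone carbonyl C2, the tetrahedral intermediate expels the ring-A aryloxide to give dioxetanone 16, and retro-[2+2] loss of CO2 leaves the C3 ketone beside the C4 ketone and frees O1 as the phenol. The closest known reaction types are the base/O2 oxidative decarboxylation of α-carbanions of aryl esters through 1,2-dioxetanones (2-coumaranone and luciferin-type chemiluminescence), the Cu/O2 cleavage of 2-aryl-1,3-dicarbonyl compounds to 1,2-diketones, and the dioxygenative excision of one ring carbon from flavonols; the one-carbon excision from a 3-aryl-4-hydroxycoumarin to a benzil is not assumed to be established. No ring of the product is closed (the lactone is opened, and the dioxetanone is only a transient 4-exo-trig closure) and no stereocentre is formed, the C3 centre of 15 being destroyed. The selectivity needed is peroxide attack at C2 and not at C4, which would cut C3–C4: C4 is an aryl ketone deactivated by three oxygen donors on ring A and screened by the peri 5-OMe, whereas C2 is an aryl ester with a good aryloxide leaving group. If the peroxide is instead reduced to the 3-hydroxy dione, hydrolysis, decarboxylation and Cu/O2 oxidation of the resulting benzoin should converge on the same dione, and triplet O2 with Cu(II) should leave the prenyl and chromene alkenes untouched because no singlet oxygen or electrophilic oxidant is present.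

Step 10
Reactants: 17 1-{4-[(tert-butyldimethylsilyl)oxy]phenyl}-2-[7-hydroxy-5-methoxy-2,2-dimethyl-8-(3-methylbut-2-en-1-yl)-2H-chromen-6-yl]ethane-1,2-dione
Product: 18 Derrisdione A, 1-[7-hydroxy-5-methoxy-2,2-dimethyl-8-(3-methylbut-2-en-1-yl)-2H-chromen-6-yl]-2-(4-hydroxyphenyl)ethane-1,2-dione
Conditions: TBAF (1.1 equiv), AcOH (1.1 equiv), THF, 0 °C
Reagents that add atoms: none
Why: Fluoride-mediated cleavage of the aryl silyl ether, buffered with acetic acid so that the 1,2-dione and the ortho-prenyl phenol are not exposed to strong base.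

**Compound list**

1 | 5-methoxybenzene-1,3-diol (5-methoxyresorcinol) | COc1cc(O)cc(O)c1 | starting material
2 | 1-methoxy-3,5-bis(methoxymethoxy)benzene | COCOc1cc(OC)cc(OCOC)c1 | intermediate
3 | [4-methoxy-2,6-bis(methoxymethoxy)phenyl]lithium | [Li]c1c(OCOC)cc(OC)cc1OCOC | intermediate
4 | 5-methoxy-1,3-bis(methoxymethoxy)-2-(3-methylbut-2-en-1-yl)benzene | COCOc1cc(OC)cc(OCOC)c1CC=C(C)C | intermediate
5 | [6-methoxy-2,4-bis(methoxymethoxy)-3-(3-methylbut-2-en-1-yl)phenyl]lithium | [Li]c1c(OC)cc(OCOC)c(CC=C(C)C)c1OCOC | intermediate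
6 | methyl 6-methoxy-2,4-bis(methoxymethoxy)-3-(3-methylbut-2-en-1-yl)benzoate | COC(=O)c1c(OC)cc(OCOC)c(CC=C(C)C)c1OCOC | intermediate
7 | methyl 2,4-dihydroxy-6-methoxy-3-(3-methylbut-2-en-1-yl)benzoate | COC(=O)c1c(OC)cc(O)c(CC=C(C)C)c1O | intermediate
8 | methyl 6-hydroxy-2-methoxy-3-(3-methylbut-2-en-1-ylidene)-5-(3-methylbut-2-en-1-yl)-4-oxocyclohexa-1,5-diene-1-carboxylate (ortho-quinone methide, alkene geometry not defined) | COC(=O)C1=C(OC)C(=CC=C(C)C)C(=O)C(CC=C(C)C)=C1O | intermediate
9 | methyl 7-hydroxy-5-methoxy-2,2-dimethyl-8-(3-methylbut-2-en-1-yl)-2H-chromene-6-carboxylate | COC(=O)c1c(OC)c2C=CC(C)(C)Oc2c(CC=C(C)C)c1O | intermediate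
10 | (4-hydroxyphenyl)acetic acid | OC(=O)Cc1ccc(O)cc1 | starting material
11 | tert-butyldimethylsilyl {4-[(tert-butyldimethylsilyl)oxy]phenyl}acetate | CC(C)(C)[Si](C)(C)OC(=O)Cc1ccc(O[Si](C)(C)C(C)(C)C)cc1 | intermediate
12 | {4-[(tert-butyldimethylsilyl)oxy]phenyl}acetic acid | CC(C)(C)[Si](C)(C)Oc1ccc(CC(=O)O)cc1 | intermediate
13 | methyl 7-[(2-{4-[(tert-butyldimethylsilyl)oxy]phenyl}acetyl)oxy]-5-methoxy-2,2-dimethyl-8-(3-methylbut-2-en-1-yl)-2H-chromene-6-carboxylate | COC(=O)c1c(OC)c2C=CC(C)(C)Oc2c(CC=C(C)C)c1OC(=O)Cc1ccc(O[Si](C)(C)C(C)(C)C)cc1 | intermediate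
14 | 3-{4-[(tert-butyldimethylsilyl)oxy]phenyl}-4-hydroxy-5-methoxy-8,8-dimethyl-10-(3-methylbut-2-en-1-yl)-2H,8H-pyrano[3,2-g]chromen-2-one (4'-O-TBS-scandenin) | COc1c2C=CC(C)(C)Oc2c(CC=C(C)C)c2OC(=O)C(c3ccc(O[Si](C)(C)C(C)(C)C)cc3)=C(O)c12 | intermediate
15 | 3-{4-[(tert-butyldimethylsilyl)oxy]phenyl}-3-hydroperoxy-5-methoxy-8,8-dimethyl-10-(3-methylbut-2-en-1-yl)-2H,8H-pyrano[3,2-g]chromene-2,4(3H)-dione (racemic at C3) | COc1c2C=CC(C)(C)Oc2c(CC=C(C)C)c2OC(=O)C(OO)(c3ccc(O[Si](C)(C)C(C)(C)C)cc3)C(=O)c12 | intermediate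
16 | 4-{4-[(tert-butyldimethylsilyl)oxy]phenyl}-4-[7-hydroxy-5-methoxy-2,2-dimethyl-8-(3-methylbut-2-en-1-yl)-2H-chromene-6-carbonyl]-1,2-dioxetan-3-one (racemic) | COc1c2C=CC(C)(C)Oc2c(CC=C(C)C)c(O)c1C(=O)C1(c2ccc(O[Si](C)(C)C(C)(C)C)cc2)OOC1=O | intermediate
17 | 1-{4-[(tert-butyldimethylsilyl)oxy]phenyl}-2-[7-hydroxy-5-methoxy-2,2-dimethyl-8-(3-methylbut-2-en-1-yl)-2H-chromen-6-yl]ethane-1,2-dione (4'-O-TBS-derrisdione A) | COc1c2C=CC(C)(C)Oc2c(CC=C(C)C)c(O)c1C(=O)C(=O)c1ccc(O[Si](C)(C)C(C)(C)C)cc1 | intermediate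
18 | Derrisdione A, 1-[7-hydroxy-5-methoxy-2,2-dimethyl-8-(3-methylbut-2-en-1-yl)-2H-chromen-6-yl]-2-(4-hydroxyphenyl)ethane-1,2-dione (achiral) | COc1c2c(c(CC=C(C)C)c(O)c1C(=O)C(=O)c1ccc(O)cc1)OC(C)(C)C=C2 | target

**Step count.** Total: 10 steps. Longest linear sequence: 9 steps (steps 1–5 and 7–10; step 6 is a one-step side branch).

**Steps most likely to fail**

Step 9 (Proposed new method). The C3 peroxide may collapse through the C4 ketone instead of the lactone carbonyl, which would cut C3–C4 and give a ring-A carboxylic acid carrying an aryl glyoxylate ester. The strongly stabilised enolate may also fail to turn over with Cu(II)/O2, or the doubly activated prenyl CH2 may autoxidise. The fallback uses known chemistry, sets out from 14 and returns at 17. Enolate hydroxylation of 14 (KHMDS, THF, −78 °C, then 2-(phenylsulfonyl)-3-phenyloxaziridine) should give 3-{4-[(tert-butyldimethylsilyl)oxy]phenyl}-3-hydroxy-5-methoxy-8,8-dimethyl-10-(3-methylbut-2-en-1-yl)-2H,8H-pyrano[3,2-g]chromene-2,4(3H)-dione F1. Mild hydrolysis of this activated aryl lactone (NaHCO3, THF–H2O, 40 °C) with spontaneous decarboxylation of the α-hydroxy-β-keto acid should give the benzoin 2-{4-[(tert-butyldimethylsilyl)oxy]phenyl}-2-hydroxy-1-[7-hydroxy-5-methoxy-2,2-dimethyl-8-(3-methylbut-2-en-1-yl)-2H-chromen-6-yl]ethan-1-one F2. Oxidation of the benzoin with activated MnO2 in CH2Cl2 at rt should then give 17.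

Step 8. E1cB loss of the arylketene from the benzylic ester enolate, which returns the phenoxide of 9, may outrun closure onto the hindered, electron-rich benzoate; acylation of the hindered chelated phenol in step 7 may be slow for the same steric reason. The fallback sets out from 9 and returns at 14, bringing in the aryl group after ring closure. Acetylation of 9 (Ac2O, Et3N, DMAP, CH2Cl2) should give methyl 7-acetoxy-5-methoxy-2,2-dimethyl-8-(3-methylbut-2-en-1-yl)-2H-chromene-6-carboxylate F3. Dieckmann closure of the small acetate enolate (LiHMDS, THF, −78 to 0 °C) should give 4-hydroxy-5-methoxy-8,8-dimethyl-10-(3-methylbut-2-en-1-yl)-2H,8H-pyrano[3,2-g]chromen-2-one F4. Pinhey C3-arylation of F4 with {4-[(tert-butyldimethylsilyl)oxy]phenyl}lead triacetate F5 (made from the commercial arylboronic acid and Pb(OAc)4 with cat. Hg(OAc)2 in CHCl3) in CHCl3–pyridine at 40–60 °C should give 14.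

Step 3. Lateral deprotonation of the benzylic–allylic CH2 that lies between the two OMOM groups may compete with ring metalation, and the aryllithium may add twice to the chloroformate. The fallback sets out from 4 and returns at 6, replacing deprotonation by halogen–metal exchange. Electrophilic bromination of the most activated ring position (NBS, 1.0 equiv, MeCN, 0 °C) should give 2-bromo-1-methoxy-3,5-bis(methoxymethoxy)-4-(3-methylbut-2-en-1-yl)benzene F6. Bromine–lithium exchange (t-BuLi, 2.1 equiv, THF, −78 °C), which is faster than any deprotonation, followed by addition to excess ClCO2Me should give 6.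

**Further compounds**

F1 | step 9 | 3-{4-[(tert-butyldimethylsilyl)oxy]phenyl}-3-hydroxy-5-methoxy-8,8-dimethyl-10-(3-methylbut-2-en-1-yl)-2H,8H-pyrano[3,2-g]chromene-2,4(3H)-dione (racemic) | COc1c2C=CC(C)(C)Oc2c(CC=C(C)C)c2OC(=O)C(O)(c3ccc(O[Si](C)(C)C(C)(C)C)cc3)C(=O)c12
F2 | step 9 | 2-{4-[(tert-butyldimethylsilyl)oxy]phenyl}-2-hydroxy-1-[7-hydroxy-5-methoxy-2,2-dimethyl-8-(3-methylbut-2-en-1-yl)-2H-chromen-6-yl]ethan-1-one (racemic) | COc1c2C=CC(C)(C)Oc2c(CC=C(C)C)c(O)c1C(=O)C(O)c1ccc(O[Si](C)(C)C(C)(C)C)cc1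
F3 | step 8 | methyl 7-acetoxy-5-methoxy-2,2-dimethyl-8-(3-methylbut-2-en-1-yl)-2H-chromene-6-carboxylate | COC(=O)c1c(OC)c2C=CC(C)(C)Oc2c(CC=C(C)C)c1OC(C)=O
F4 | step 8 | 4-hydroxy-5-methoxy-8,8-dimethyl-10-(3-methylbut-2-en-1-yl)-2H,8H-pyrano[3,2-g]chromen-2-one | COc1c2C=CC(C)(C)Oc2c(CC=C(C)C)c2OC(=O)C=C(O)c12
F5 | step 8 | {4-[(tert-butyldimethylsilyl)oxy]phenyl}lead triacetate | CC(=O)O[Pb](OC(C)=O)(OC(C)=O)c1ccc(O[Si](C)(C)C(C)(C)C)cc1
F6 | step 3 | 2-bromo-1-methoxy-3,5-bis(methoxymethoxy)-4-(3-methylbut-2-en-1-yl)benzene | COCOc1cc(OC)c(Br)c(OCOC)c1CC=C(C)C
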